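The route rests on cutting the C3'–C4'' bond of the dimethylpyran (ring D). The other ring D atoms travel from the start as a 1,1-dimethylpropargyl ether on O2' of ring B, which also protects that phenol. The key step, a gold-catalysed 6-endo-dig hydroarylation, closes ring D on the otherwise unprotected isoflavan as the last operation. It exploits that C3' is the only free carbon ortho to O2'. Lying between O2' and O4', it is also the most nucleophilic carbon of ring B. Because the O2'–C2'' bond is never broken, the free 4'-OH cannot enter the ring. C3 comes from an Evans alkylation, ring C from a Mitsunobu etherification.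

Key step: step 14

Remark: isoflavan numbering is used (ring A C4a–C8a, ring C O1–C4, ring B C1'–C6', ring D O2'–C2''–C3''–C4''–C3'–C2'); prenyl means 3-methylbut-2-en-1-yl and TIPS means triisopropylsilyl.

Step 1
Reactants: 1 3,5-dimethoxyphenol
Product: 2 (3,5-dimethoxyphenoxy)triisopropylsilane
Conditions: i-Pr3SiCl, imidazole, DMF, rt
Reagents that add atoms: triisopropylsilyl chloride, CC(C)[Si](Cl)(C(C)C)C(C)C
Why: Imidazole-promoted silylation of a phenol installs a bulky, poorly coordinating group that steers the metalation in step 2 and later protects the future O1.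

Step 2
Reactants: 2 (3,5-dimethoxyphenoxy)triisopropylsilane; 3 prenyl bromide
Product: 5 (3,5-dimethoxy-4-prenylphenoxy)triisopropylsilane, via aryllithium 4 (not isolated)
Conditions: n-BuLi, THF, 0 °C to rt; then 3, −78 °C to rt
Reagents that add atoms: prenyl bromide 3, CC(C)=CCBr; n-butyllithium, [Li]CCCC (lithium of 4 only)
Why: Directed ortho-metalation followed by SN2 alkylation: the carbon between the two methoxy groups is the most acidic and doubly coordinated site, the positions next to the bulky silyl ether are shielded, and the aryllithium should attack the primary carbon of 3.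

Step 3
Reactants: 5 (3,5-dimethoxy-4-prenylphenoxy)triisopropylsilane
Product: 7 2,4-dimethoxy-3-prenyl-6-(triisopropylsilyloxy)benzaldehyde, via aryl iminium chloride 6 (not isolated)
Conditions: POCl3, DMF, 0 °C to rt; then aq. NaOAc, 0 °C
Reagents that add atoms: N,N-dimethylformamide, CN(C)C=O (formyl carbon; nitrogen of 6 only); water, O (aldehyde oxygen); phosphoryl chloride, O=P(Cl)(Cl)Cl (chloride of 6 only)
Why: Vilsmeier-Haack formylation: the two free ring positions are equivalent by symmetry and each is ortho or para to three oxygen donors, so one aldehyde should form, and the mild chloroiminium electrophile should leave the trisubstituted alkene alone.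

Step 4
Reactants: 7 2,4-dimethoxy-3-prenyl-6-(triisopropylsilyloxy)benzaldehyde
Product: 8 [2,4-dimethoxy-3-prenyl-6-(triisopropylsilyloxy)phenyl]methanol
Conditions: NaBH4, THF–MeOH, 0 °C
Reagents that add atoms: none
Why: Borohydride reduction of an aromatic aldehyde touches neither the alkene nor the TIPS ether, which is too bulky to migrate readily to the new alkoxide.

Step 5
Reactants: 8 [2,4-dimethoxy-3-prenyl-6-(triisopropylsilyloxy)phenyl]methanol
Product: 9 [2-(bromomethyl)-3,5-dimethoxy-4-prenylphenoxy]triisopropylsilane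
Conditions: CBr4, PPh3, CH2Cl2, −20 °C; cold pentane filtration, used at once
Reagents that add atoms: carbon tetrabromide, BrC(Br)(Br)Br
Why: The Appel bromination runs under neutral conditions, so no HBr can add to the prenyl group, and the very electron-rich bromide is kept cold and not stored.

Step 6
Reactants: 10 methyl (2,4-dihydroxyphenyl)acetate
Product: 11 methyl [2-hydroxy-4-(triisopropylsilyloxy)phenyl]acetate
Conditions: i-Pr3SiCl (1.0 equiv), imidazole, CH2Cl2, −10 to 0 °C
Reagents that add atoms: triisopropylsilyl chloride, CC(C)[Si](Cl)(C(C)C)C(C)C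
Why: Sterically controlled monosilylation: the 4-OH is unhindered, whereas the 2-OH is flanked by the CH2CO2Me arm and hydrogen-bonded to its carbonyl, so one equivalent of the bulky chloride should react at O4.

Step 7
Reactants: 11 methyl [2-hydroxy-4-(triisopropylsilyloxy)phenyl]acetate; 12 3-chloro-3-methylbut-1-yne
Product: 13 methyl [2-(2-methylbut-3-yn-2-yloxy)-4-(triisopropylsilyloxy)phenyl]acetate
Conditions: 12, DBU, CuCl2 (1 mol %), MeCN, 0 °C
Reagents that add atoms: 3-chloro-3-methylbut-1-yne 12, CC(C)(Cl)C#C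
Why: Copper-catalysed propargylic etherification of a phenol with a tertiary propargylic chloride proceeds through a copper acetylide that ionises and is attacked at the tertiary carbon, at a temperature far below that of any sigmatropic rearrangement of the product.

Step 8
Reactants: 13 methyl [2-(2-methylbut-3-yn-2-yloxy)-4-(triisopropylsilyloxy)phenyl]acetate
Product: 14 [2-(2-methylbut-3-yn-2-yloxy)-4-(triisopropylsilyloxy)phenyl]acetic acid
Conditions: LiOH, THF–H2O, 0 °C; then 1 M HCl to pH 4
Reagents that add atoms: lithium hydroxide, [Li+].[OH-]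
Why: Saponification of an unhindered methyl arylacetate should be fast enough at 0 °C for the aryl TIPS ether, the most base-stable of the common aryl silyl ethers, to survive.

Step 9
Reactants: 14 [2-(2-methylbut-3-yn-2-yloxy)-4-(triisopropylsilyloxy)phenyl]acetic acid; 15 (4R)-4-benzyl-1,3-oxazolidin-2-one
Product: 17 (4R)-4-benzyl-3-{[2-(2-methylbut-3-yn-2-yloxy)-4-(triisopropylsilyloxy)phenyl]acetyl}-1,3-oxazolidin-2-one, via mixed pivalic anhydride 16 (not isolated)
Conditions: t-BuCOCl, Et3N, THF, −20 °C; then LiCl, 15, −20 °C to rt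
Reagents that add atoms: (4R)-4-benzyl-1,3-oxazolidin-2-one 15, O=C1N[C@H](Cc2ccccc2)CO1; pivaloyl chloride, CC(C)(C)C(=O)Cl (acyl group of 16 only)
Why: N-acylation of the Evans auxiliary through a mixed anhydride with LiCl/Et3N activation, with attack at the less hindered arylacetyl carbonyl.

Step 10
Reactants: 17 the N-arylacetyl oxazolidinone; 9 the benzylic bromide
Product: 19 (4R)-4-benzyl-3-{(2R)-3-[2,4-dimethoxy-3-prenyl-6-(triisopropylsilyloxy)phenyl]-2-[2-(2-methylbut-3-yn-2-yloxy)-4-(triisopropylsilyloxy)phenyl]propanoyl}-1,3-oxazolidin-2-one, via sodium Z-enolate 18 (not isolated)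
Conditions: NaN(SiMe3)2 (1.0 equiv), THF, −78 °C; then cold THF solution of 9, −78 to −40 °C
Reagents that add atoms: sodium bis(trimethylsilyl)amide, [Na+].C[Si](C)(C)[N-][Si](C)(C)C (sodium of 18 only)
Why: Evans asymmetric alkylation: the benzyl group of the (R)-auxiliary shields one face of the chelated Z-enolate 18, so the bromide should enter from the other face and set the future C3 as R, while one equivalent of base spares the far less acidic alkyne C–H.

Step 11
Reactants: 19 the alkylated imide
Product: 20 (2R)-3-[2,4-dimethoxy-3-prenyl-6-(triisopropylsilyloxy)phenyl]-2-[2-(2-methylbut-3-yn-2-yloxy)-4-(triisopropylsilyloxy)phenyl]propan-1-ol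
Conditions: LiBH4, MeOH (1 equiv), Et2O, 0 °C
Reagents that add atoms: none
Why: Reductive cleavage of an N-acyl oxazolidinone with LiBH4 is weakly basic, should not epimerise the α-aryl stereocentre, and leaves alkyne, alkene and silyl ethers untouched.

Step 12
Reactants: 20 the bis-silyl alcohol
Product: 21 2-{(2R)-3-hydroxy-2-[4-hydroxy-2-(2-methylbut-3-yn-2-yloxy)phenyl]propyl}-3,5-dimethoxy-4-prenylphenol
Conditions: Bu4NF, AcOH, THF, 0 °C
Reagents that add atoms: none
Why: Fluoride cleavage removes both aryl silyl ethers in one operation, and the acetic acid buffer keeps the medium from becoming strongly basic.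

Step 13
Reactants: 21 the triol
Product: 22 (3R)-4'-hydroxy-5,7-dimethoxy-2'-(2-methylbut-3-yn-2-yloxy)-6-prenylisoflavan
Conditions: PPh3, DIAD, THF (0.01 M), 0 °C to rt
Reagents that add atoms: none
Why: Intramolecular Mitsunobu etherification closes ring C in the 6-exo-tet mode: only the ring A phenol can reach the activated C2, since O2' is blocked as the propargyl ether and the 4'-OH is out of reach, and C3 takes no part.

Step 14
Reactants: 22 (3R)-4'-hydroxy-5,7-dimethoxy-2'-(2-methylbut-3-yn-2-yloxy)-6-prenylisoflavan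
Product: 24 kanzonol I, via vinylgold chromene 23 (not isolated)
Conditions: (Ph3P)AuNTf2 (3 mol %), CH2Cl2, rt
Reagents that add atoms: (Ph3P)AuNTf2, c1ccc(cc1)P(c1ccccc1)c1ccccc1.[Au+].O=S(=O)([N-]S(=O)(=O)C(F)(F)F)C(F)(F)F (gold and phosphine of 23 only)
Why: The cationic monovalent gold centre binds the terminal alkyne of 22 as a π-acid, C3' of ring B attacks the terminal alkyne carbon, loss of the C3' proton rearomatises ring B to vinylgold 23, and protodeauration by the released HNTf2 gives 24 and returns the catalyst. The closest known reaction type is the gold-catalysed intramolecular hydroarylation (Friedel-Crafts-type alkenylation) of aryl propargyl ethers, 1,1-dimethylpropargyl ethers included, to 2H-chromenes. Ring D closes in the 6-endo-dig mode, the mode regularly seen with aryl propargyl ethers because attack on the internal alkyne carbon would build a strained 3-methylene-2,3-dihydrobenzofuran, and the geminal methyl groups fold the chain towards C3'. No stereocentre is formed, and C3 meets neither base nor strong acid at room temperature. Site selectivity lies in the substrate: of the two carbons ortho to O2', C1' is fully substituted and C3' is doubly activated by O2' and the free 4'-OH, and because the O2'–C2'' bond made in step 7 stays intact the 4'-OH cannot become the ring oxygen, as it could in a thermal Claisen route through a 3'-allenylresorcinol with two ortho hydroxyl groups. Chemoselectivity for the alkyne over the prenyl alkene rests on the stronger activation of alkynes by gold and on the lack of any nucleophile near the alkene, which is flanked by two methyl ethers.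

Compound list
1 | 3,5-dimethoxyphenol | COc1cc(O)cc(OC)c1 | starting material
2 | (3,5-dimethoxyphenoxy)triisopropylsilane | COc1cc(OC)cc(O[Si](C(C)C)(C(C)C)C(C)C)c1 | intermediate
3 | prenyl bromide (1-bromo-3-methylbut-2-ene) | CC(C)=CCBr | starting material
4 | 2,6-dimethoxy-4-(triisopropylsilyloxy)phenyllithium | COc1cc(O[Si](C(C)C)(C(C)C)C(C)C)cc(OC)c1[Li] | intermediate
5 | (3,5-dimethoxy-4-prenylphenoxy)triisopropylsilane | COc1cc(O[Si](C(C)C)(C(C)C)C(C)C)cc(OC)c1CC=C(C)C | intermediate
6 | {[2,4-dimethoxy-3-prenyl-6-(triisopropylsilyloxy)phenyl]methylidene}dimethylammonium chloride | COc1cc(O[Si](C(C)C)(C(C)C)C(C)C)c(C=[N+](C)C)c(OC)c1CC=C(C)C.[Cl-] | intermediate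
7 | 2,4-dimethoxy-3-prenyl-6-(triisopropylsilyloxy)benzaldehyde | COc1cc(O[Si](C(C)C)(C(C)C)C(C)C)c(C=O)c(OC)c1CC=C(C)C | intermediate
8 | [2,4-dimethoxy-3-prenyl-6-(triisopropylsilyloxy)phenyl]methanol | COc1cc(O[Si](C(C)C)(C(C)C)C(C)C)c(CO)c(OC)c1CC=C(C)C | intermediate
9 | [2-(bromomethyl)-3,5-dimethoxy-4-prenylphenoxy]triisopropylsilane | COc1cc(O[Si](C(C)C)(C(C)C)C(C)C)c(CBr)c(OC)c1CC=C(C)C | intermediate
10 | methyl (2,4-dihydroxyphenyl)acetate | COC(=O)Cc1ccc(O)cc1O | starting material
11 | methyl [2-hydroxy-4-(triisopropylsilyloxy)phenyl]acetate | COC(=O)Cc1ccc(O[Si](C(C)C)(C(C)C)C(C)C)cc1O | intermediate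
12 | 3-chloro-3-methylbut-1-yne | CC(C)(Cl)C#C | starting material
13 | methyl [2-(2-methylbut-3-yn-2-yloxy)-4-(triisopropylsilyloxy)phenyl]acetate | COC(=O)Cc1ccc(O[Si](C(C)C)(C(C)C)C(C)C)cc1OC(C)(C)C#C | intermediate
14 | [2-(2-methylbut-3-yn-2-yloxy)-4-(triisopropylsilyloxy)phenyl]acetic acid | OC(=O)Cc1ccc(O[Si](C(C)C)(C(C)C)C(C)C)cc1OC(C)(C)C#C | intermediate
15 | (4R)-4-benzyl-1,3-oxazolidin-2-one | O=C1N[C@H](Cc2ccccc2)CO1 | starting material
16 | mixed anhydride of 14 and pivalic acid | CC(C)(C)C(=O)OC(=O)Cc1ccc(O[Si](C(C)C)(C(C)C)C(C)C)cc1OC(C)(C)C#C | intermediate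
17 | (4R)-4-benzyl-3-{[2-(2-methylbut-3-yn-2-yloxy)-4-(triisopropylsilyloxy)phenyl]acetyl}-1,3-oxazolidin-2-one | O=C(Cc1ccc(O[Si](C(C)C)(C(C)C)C(C)C)cc1OC(C)(C)C#C)N1[C@H](Cc2ccccc2)COC1=O | intermediate
18 | sodium (Z)-enolate of 17 | [Na+].[O-]/C(=C\c1ccc(O[Si](C(C)C)(C(C)C)C(C)C)cc1OC(C)(C)C#C)N1[C@H](Cc2ccccc2)COC1=O | intermediate
19 | (4R)-4-benzyl-3-[(2R)-2,3-diarylpropanoyl]-1,3-oxazolidin-2-one (aryl groups as named in step 10) | O=C([C@H](Cc1c(OC)c(CC=C(C)C)c(OC)cc1O[Si](C(C)C)(C(C)C)C(C)C)c1ccc(O[Si](C(C)C)(C(C)C)C(C)C)cc1OC(C)(C)C#C)N1[C@H](Cc2ccccc2)COC1=O | intermediate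
20 | (2R)-3-[2,4-dimethoxy-3-prenyl-6-(triisopropylsilyloxy)phenyl]-2-[2-(2-methylbut-3-yn-2-yloxy)-4-(triisopropylsilyloxy)phenyl]propan-1-ol | OC[C@H](Cc1c(OC)c(CC=C(C)C)c(OC)cc1O[Si](C(C)C)(C(C)C)C(C)C)c1ccc(O[Si](C(C)C)(C(C)C)C(C)C)cc1OC(C)(C)C#C | intermediate
21 | 2-{(2R)-3-hydroxy-2-[4-hydroxy-2-(2-methylbut-3-yn-2-yloxy)phenyl]propyl}-3,5-dimethoxy-4-prenylphenol | OC[C@H](Cc1c(OC)c(CC=C(C)C)c(OC)cc1O)c1ccc(O)cc1OC(C)(C)C#C | intermediate
22 | (3R)-4'-hydroxy-5,7-dimethoxy-2'-(2-methylbut-3-yn-2-yloxy)-6-prenylisoflavan | COc1cc2c(c(OC)c1CC=C(C)C)C[C@H](c1ccc(O)cc1OC(C)(C)C#C)CO2 | intermediate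
23 | C3''-(triphenylphosphinegold) derivative of 24 | COc1cc2c(c(OC)c1CC=C(C)C)C[C@H](c1ccc(O)c3c1OC(C)(C)C([Au-][P+](c1ccccc1)(c1ccccc1)c1ccccc1)=C3)CO2 | intermediate
24 | kanzonol I, (3R) | COc1cc2c(c(OC)c1CC=C(C)C)C[C@H](c1ccc(O)c3c1OC(C)(C)C=C3)CO2 | target

Total step count: 14. Longest linear sequence: 10 steps (steps 1–5 and 10–14).

Steps most likely to fail:

First, step 14. The gold-bound alkyne may trigger heterolysis of the tertiary propargylic C–O bond, with loss of the five-carbon unit. The acid set free in the cycle may also oligomerise the electron-rich chromene. The fallback replaces π-acid catalysis by a pericyclic cascade; it sets out from 22 and returns at 24. The free 4'-OH would be silylated (i-Pr3SiCl, imidazole, DMF) to the 4'-O-triisopropylsilyl ether F1. Heating F1 in o-xylene at 140 °C should take it through the aromatic propargyl Claisen rearrangement, enolisation, 1,5-hydrogen shift and oxa-6π electrocyclisation to the silylated chromene F2. With O4' capped, only O2' carries the hydrogen needed for the shift, so only O2' can close the ring. Bu4NF in THF then gives 24.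

Second, step 10. The very electron-rich bromide 9 may ionise and alkylate itself in a Friedel-Crafts manner before it meets the enolate. Proton exchange between product and enolate may also erode the diastereomeric purity. The fallback replaces substitution on a halide by conjugate addition to an ortho-quinone methide released from a bench-stable precursor; it sets out from 8 (with 18) and returns at 21. Bu4NF would free the salicyl alcohol F3. 4-Methylbenzenesulfinic acid in CH2Cl2 would convert F3 into the crystalline sulfone F4. Added at −78 °C to enolate 18 with one further equivalent of NaN(SiMe3)2, F4 should lose sulfinate from its phenoxide on warming to about −30 °C. This gives the ortho-quinone methide F5, which the shielded enolate should trap at its methylene carbon from the same face as in step 10, giving the phenol imide F6. Immediate LiBH4 reduction would give the diol F7, whether or not F6 has lactonised in between. Bu4NF/AcOH then gives 21.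

Third, step 6. The two phenols may be poorly discriminated, and double silylation may occur. The fallback masks O2 in a temporary ring instead of relying on steric bias; it sets out from 10 and returns at 11. Catalytic TsOH in refluxing toluene with removal of methanol would close the lactone 6-hydroxy-1-benzofuran-2(3H)-one F8. Its only free hydroxyl would be silylated (i-Pr3SiCl, imidazole) to the silyl lactone F9. Methanolysis (MeOH, catalytic Et3N, rt) would open F9 to 11.

Further compounds
F1 | step 14 | (3R)-5,7-dimethoxy-2'-(2-methylbut-3-yn-2-yloxy)-6-prenyl-4'-(triisopropylsilyloxy)isoflavan | COc1cc2c(c(OC)c1CC=C(C)C)C[C@H](c1ccc(O[Si](C(C)C)(C(C)C)C(C)C)cc1OC(C)(C)C#C)CO2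
F2 | step 14 | 4'-O-triisopropylsilyl ether of kanzonol I, (3R) | COc1cc2c(c(OC)c1CC=C(C)C)C[C@H](c1ccc(O[Si](C(C)C)(C(C)C)C(C)C)c3c1OC(C)(C)C=C3)CO2
F3 | step 10 | 2-(hydroxymethyl)-3,5-dimethoxy-4-prenylphenol | COc1cc(O)c(CO)c(OC)c1CC=C(C)C
F4 | step 10 | 3,5-dimethoxy-2-[(4-methylphenyl)sulfonylmethyl]-4-prenylphenol | COc1cc(O)c(CS(=O)(=O)c2ccc(C)cc2)c(OC)c1CC=C(C)C
F5 | step 10 | 3,5-dimethoxy-6-methylidene-4-prenylcyclohexa-2,4-dien-1-one | COC1=CC(=O)C(=C)C(OC)=C1CC=C(C)C
F6 | step 10 | (4R)-4-benzyl-3-{(2R)-3-(6-hydroxy-2,4-dimethoxy-3-prenylphenyl)-2-[2-(2-methylbut-3-yn-2-yloxy)-4-(triisopropylsilyloxy)phenyl]propanoyl}-1,3-oxazolidin-2-one | O=C([C@H](Cc1c(OC)c(CC=C(C)C)c(OC)cc1O)c1ccc(O[Si](C(C)C)(C(C)C)C(C)C)cc1OC(C)(C)C#C)N1[C@H](Cc2ccccc2)COC1=O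
F7 | step 10 | 2-{(2R)-3-hydroxy-2-[2-(2-methylbut-3-yn-2-yloxy)-4-(triisopropylsilyloxy)phenyl]propyl}-3,5-dimethoxy-4-prenylphenol | OC[C@H](Cc1c(OC)c(CC=C(C)C)c(OC)cc1O)c1ccc(O[Si](C(C)C)(C(C)C)C(C)C)cc1OC(C)(C)C#C
F8 | step 6 | 6-hydroxy-1-benzofuran-2(3H)-one | O=C1Cc2ccc(O)cc2O1
F9 | step 6 | 6-(triisopropylsilyloxy)-1-benzofuran-2(3H)-one | O=C1Cc2ccc(O[Si](C(C)C)(C(C)C)C(C)C)cc2O1
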